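**Retrosynthetic overview**
- Ring C is closed last: the O1–C8a bond forms by intramolecular SNAr of the enolate of 1,3-diketone 28 on a C8a fluoride. Diketone 28 comes from acid chloride 26 (ring A plus pyran) and ketone 25 (ring B plus oxepine) by C3–C4 acylation.
- Ketone 25: the oxepine O–C(=CMe2) bond is closed by copper-catalysed O-vinylation of the 2'-phenol. Its side chain comes from the dianion of acetophenone 22 and dibromide 21.
- Acid 16 comes from chromene 14 by lithiation at C4a and CO2. Chromene 14 comes from aryl triflate 8, DMF and an alkenylzinc: the C7≡C8 aryne takes the pyran oxygen at C7 and the pyran carbon C4'' at C8, the zinc reagent makes the C4''–C3'' bond, and a 6π closure makes O–C2''.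
- Enabling feature: on ring A the pyran oxygen (on C7) and the pyran carbon (on C8) are neighbours, and C8 lies next to C8a, which carries O1 in the target. A fluorine held on C8a polarises the C7≡C8 aryne, guides the ring A metalations and is finally displaced by O1.
- Ring order: pyran on ring A (step 6); oxepine on ring B (step 12, separate branch); ring C last (step 14).

Key step: step 6

Remark: flavone numbering is used (O1, C2–C4, C4a–C8a; ring B C1'–C6'; pyran atoms C2''–C4''). The target has no stereocentre and every chiral intermediate is racemic. The solution of 2-methylprop-1-enylmagnesium bromide in THF is assumed to be bought.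

**Step 1**
Reactants: 1 3-fluoro-5-methoxyphenol
Product: 2 3-fluoro-5-methoxyphenyl N,N-diethylcarbamate
Conditions: Et2NCOCl, K2CO3, MeCN, reflux
Reagents that add atoms: N,N-diethylcarbamoyl chloride, CCN(CC)C(Cl)=O
Why: Carbamoylation of the phenoxide (O-acylation) installs the strongest oxygen-based director for ortho-metalation, which is removed again in step 4.

**Step 2**
Reactants: 2 3-fluoro-5-methoxyphenyl N,N-diethylcarbamate
Product: 4 3-fluoro-5-methoxy-2-(trimethylsilyl)phenyl N,N-diethylcarbamate, via 2-lithio carbamate 3 (not isolated)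
Conditions: s-BuLi, TMEDA, THF, −78 °C; then Me3SiCl, −78 °C to rt
Reagents that add atoms: chlorotrimethylsilane, C[Si](C)(C)Cl
Why: Directed ortho-metalation removes the most acidic hydrogen, the one between the O-carbamate and fluorine, and the silyl quench at −78 °C should precede both anionic Fries migration and loss of LiF.

**Step 3**
Reactants: 4 3-fluoro-5-methoxy-2-(trimethylsilyl)phenyl N,N-diethylcarbamate
Product: 6 3-fluoro-5-methoxy-6-(3-methylbut-2-en-1-yl)-2-(trimethylsilyl)phenyl N,N-diethylcarbamate, via 6-lithio carbamate 5 (not isolated)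
Conditions: s-BuLi, TMEDA, THF, −78 °C; then 1-bromo-3-methylbut-2-ene, CuBr·SMe2 (10 mol %), −78 to −40 °C
Reagents that add atoms: 1-bromo-3-methylbut-2-ene, CC(C)=CCBr
Why: A second directed ortho-metalation should take the remaining position ortho to the carbamate (flanked by OMe; the carbamate outranks fluorine as director), and copper-catalysed SN2 allylation at the primary carbon of the bromide then gives the linear prenyl group.

**Step 4**
Reactants: 6 3-fluoro-5-methoxy-6-(3-methylbut-2-en-1-yl)-2-(trimethylsilyl)phenyl N,N-diethylcarbamate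
Product: 7 3-fluoro-5-methoxy-6-(3-methylbut-2-en-1-yl)-2-(trimethylsilyl)phenol
Conditions: LiAlH4, THF, 0 °C to reflux; then H2O, pH 7 buffer
Reagents that add atoms: none
Why: Hydride reduction of the aryl carbamate (acyl C–O cleavage) frees the hindered phenol and should leave the C–Si bond, the C–F bond and the alkene untouched.

**Step 5**
Reactants: 7 3-fluoro-5-methoxy-6-(3-methylbut-2-en-1-yl)-2-(trimethylsilyl)phenol
Product: 8 3-fluoro-5-methoxy-6-(3-methylbut-2-en-1-yl)-2-(trimethylsilyl)phenyl trifluoromethanesulfonate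
Conditions: Tf2O, pyridine, CH2Cl2, 0 °C
Reagents that add atoms: trifluoromethanesulfonic anhydride, O=S(=O)(OS(=O)(=O)C(F)(F)F)C(F)(F)F
Why: O-sulfonylation of the phenol gives the ortho-silyl aryl triflate, the standard fluoride-triggered aryne precursor.

**Step 6**
Reactants: 8 3-fluoro-5-methoxy-6-(3-methylbut-2-en-1-yl)-2-(trimethylsilyl)phenyl trifluoromethanesulfonate
Product: 14 5-fluoro-7-methoxy-2,2-dimethyl-8-(3-methylbut-2-en-1-yl)-2H-chromene, via aryne 9 (not isolated), via benzoxete 10 (not isolated), via aminomethide 11 (not isolated), via allylic amine 12 (not isolated), via dienone 13 (not isolated)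
Conditions: 2-methylprop-1-enylmagnesium bromide and ZnCl2 (2:1) premixed in THF, 0 °C; add to 8, CsF, DMF, 0 °C to rt; then AcOH, 80 °C
Reagents that add atoms: N,N-dimethylformamide, CN(C)C=O; 2-methylprop-1-enylmagnesium bromide, CC(C)=C[Mg]Br
Why: Proposed new method: fluoride removes the silyl group and triflate leaves to give aryne 9, whose C7≡C8 bond is polarised by the fluorine on C8a, so the DMF oxygen should attack C7 (the carbon remote from fluorine, the developing carbanion on C8 being stabilised by the adjacent C–F bond) and the formyl carbon should close onto C8; benzoxete 10 then opens to aminomethide 11. Bis(2-methylprop-1-enyl)zinc, made beforehand by transmetalation of the Grignard reagent with ZnCl2, should add its CH carbon to the exocyclic iminium-like carbon of 11, which makes the C4''–C3'' bond and gives the zinc phenoxide of 12, and warming with AcOH should expel dimethylamine to give dienone 13. The pyran, the only ring closed, forms by thermal disrotatory 6π oxa-electrocyclisation of the 1-oxatriene in 13 (O to CMe2). The closest known reaction types are the insertion of arynes into the C=O bond of formamides with trapping of the ring-opened intermediate by dialkylzincs, and the amine-loss/6π closure by which salicylaldehydes, secondary amines and alkenylboronic acids give 2H-chromenes; the alkenyl transfer and the merger of both in one flask are untested. No stereocentre remains in 14, since the aminated carbon of 10 and 12 is racemic and becomes sp2. The step needs O-at-C7/C-at-C8 regioselectivity, secured by the C8a fluorine, and preference for DMF over an ene reaction of the aryne with a prenyl group, secured by DMF as solvent.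

**Step 7**
Reactants: 14 5-fluoro-7-methoxy-2,2-dimethyl-8-(3-methylbut-2-en-1-yl)-2H-chromene
Product: 16 5-fluoro-7-methoxy-2,2-dimethyl-8-(3-methylbut-2-en-1-yl)-2H-chromene-6-carboxylic acid, via 6-lithiochromene 15 (not isolated)
Conditions: s-BuLi, THF, −78 °C; CO2 (gas), −78 °C to rt; cold 1 M HCl
Reagents that add atoms: carbon dioxide, O=C=O
Why: Directed ortho-lithiation at the single aromatic C–H, flanked by F and OMe, followed by carboxylation places the future C4 carbon on C4a.

**Step 8**
Reactants: 17 3-methylbut-2-enal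
Product: 19 2-bromo-3-methylbut-2-enal, via dibromo aldehyde 18 (not isolated)
Conditions: Br2, CH2Cl2, −20 °C; then Et3N, 0 °C to rt
Reagents that add atoms: bromine, BrBr
Why: Bromine addition and base-induced loss of HBr through the acidic α-hydrogen (α-bromination of an enal) should give the tetrasubstituted vinyl bromide with a fixed alkene position.

**Step 9**
Reactants: 19 2-bromo-3-methylbut-2-enal
Product: 20 2-bromo-3-methylbut-2-en-1-ol
Conditions: NaBH4, CeCl3·7H2O, MeOH, 0 °C
Reagents that add atoms: none
Why: Luche reduction should give clean 1,2-reduction of the enal without touching the C–Br bond.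

**Step 10**
Reactants: 20 2-bromo-3-methylbut-2-en-1-ol
Product: 21 1,2-dibromo-3-methylbut-2-ene
Conditions: CBr4, PPh3, CH2Cl2, 0 °C
Reagents that add atoms: carbon tetrabromide, BrC(Br)(Br)Br
Why: Appel bromination converts the primary allylic alcohol to the bromide under neutral conditions.

**Step 11**
Reactants: 22 1-(2-hydroxy-4,5-dimethoxyphenyl)ethan-1-one; 21 1,2-dibromo-3-methylbut-2-ene
Product: 24 4-bromo-1-(2-hydroxy-4,5-dimethoxyphenyl)-5-methylhex-4-en-1-one, via dilithium dianion 23 (not isolated)
Conditions: LiN(i-Pr)2 (2.2 equiv), THF, −78 to 0 °C; then 21, −78 °C to rt; aq. NH4Cl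
Reagents that add atoms: none
Why: Alkylation of the phenoxide–enolate dianion should occur at the more basic enolate carbon by SN2 at the allylic CH2Br, the vinylic bromide being inert to substitution.

**Step 12**
Reactants: 24 4-bromo-1-(2-hydroxy-4,5-dimethoxyphenyl)-5-methylhex-4-en-1-one
Product: 25 7,8-dimethoxy-2-(propan-2-ylidene)-3,4-dihydro-1-benzoxepin-5(2H)-one
Conditions: CuI (10 mol %), 1,10-phenanthroline (20 mol %), Cs2CO3, toluene, 110 °C
Reagents that add atoms: none
Why: Ullmann-type copper-catalysed intramolecular O-vinylation of the phenoxide closes the seven-membered oxepine, and the exocyclic C=CMe2 position is fixed because the alkene of the vinyl bromide is retained.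

**Step 13**
Reactants: 16 5-fluoro-7-methoxy-2,2-dimethyl-8-(3-methylbut-2-en-1-yl)-2H-chromene-6-carboxylic acid; 25 7,8-dimethoxy-2-(propan-2-ylidene)-3,4-dihydro-1-benzoxepin-5(2H)-one
Product: 28 4-[5-fluoro-7-methoxy-2,2-dimethyl-8-(3-methylbut-2-en-1-yl)-2H-chromene-6-carbonyl]-7,8-dimethoxy-2-(propan-2-ylidene)-3,4-dihydro-1-benzoxepin-5(2H)-one (racemic; C4 epimerisable), via acid chloride 26 (not isolated), via lithium enolate 27 (not isolated)
Conditions: 16, 1-chloro-N,N,2-trimethylprop-1-en-1-amine, CH2Cl2, 0 °C to rt; separately 25, LiN(SiMe3)2 (2.2 equiv), THF, −78 °C; combine, −78 to 0 °C; pH 7 buffer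
Reagents that add atoms: none
Why: Claisen-type C-acylation of the lithium enolate of 25 with the acid chloride, made under neutral conditions so that the prenyl and chromene alkenes see no HCl, joins C3 to C4, and the extra base holds the product as its enolate.

**Step 14**
Reactants: 28 4-[5-fluoro-7-methoxy-2,2-dimethyl-8-(3-methylbut-2-en-1-yl)-2H-chromene-6-carbonyl]-7,8-dimethoxy-2-(propan-2-ylidene)-3,4-dihydro-1-benzoxepin-5(2H)-one
Product: 29 CNP0192589.0 (target)
Conditions: K2CO3, DMF, 80 °C
Reagents that add atoms: none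
Why: Intramolecular SNAr (addition–elimination): the enolate oxygen on C2 attacks C8a, activated by the ortho C4 carbonyl, displaces fluoride through a six-membered transition state and closes ring C under basic conditions that spare the enol ether.

**Compound list**
1 | 3-fluoro-5-methoxyphenol | COc1cc(O)cc(F)c1 | starting material
2 | 3-fluoro-5-methoxyphenyl N,N-diethylcarbamate | CCN(CC)C(=O)Oc1cc(F)cc(OC)c1 | intermediate
3 | [2-(diethylcarbamoyloxy)-6-fluoro-4-methoxyphenyl]lithium | CCN(CC)C(=O)Oc1cc(OC)cc(F)c1[Li] | intermediate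
4 | 3-fluoro-5-methoxy-2-(trimethylsilyl)phenyl N,N-diethylcarbamate | CCN(CC)C(=O)Oc1cc(OC)cc(F)c1[Si](C)(C)C | intermediate
5 | [2-(diethylcarbamoyloxy)-4-fluoro-6-methoxy-3-(trimethylsilyl)phenyl]lithium | CCN(CC)C(=O)Oc1c([Li])c(OC)cc(F)c1[Si](C)(C)C | intermediate
6 | 3-fluoro-5-methoxy-6-(3-methylbut-2-en-1-yl)-2-(trimethylsilyl)phenyl N,N-diethylcarbamate | CCN(CC)C(=O)Oc1c(CC=C(C)C)c(OC)cc(F)c1[Si](C)(C)C | intermediate
7 | 3-fluoro-5-methoxy-6-(3-methylbut-2-en-1-yl)-2-(trimethylsilyl)phenol | COc1cc(F)c([Si](C)(C)C)c(O)c1CC=C(C)C | intermediate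
8 | 3-fluoro-5-methoxy-6-(3-methylbut-2-en-1-yl)-2-(trimethylsilyl)phenyl trifluoromethanesulfonate | COc1cc(F)c([Si](C)(C)C)c(OS(=O)(=O)C(F)(F)F)c1CC=C(C)C | intermediate
9 | 3-fluoro-5-methoxy-6-(3-methylbut-2-en-1-yl)benzyne (1,2-didehydrobenzene; triple bond C7≡C8 in flavone numbering) | COC1=C(CC=C(C)C)C#CC(F)=C1 | intermediate
10 | 2-(dimethylamino)-3-fluoro-5-methoxy-6-(3-methylbut-2-en-1-yl)-2H-1-benzoxete (racemic) | CN(C)C1Oc2c1c(F)cc(OC)c2CC=C(C)C | intermediate
11 | 6-[(dimethylamino)methylidene]-5-fluoro-3-methoxy-2-(3-methylbut-2-en-1-yl)cyclohexa-2,4-dien-1-one | CN(C)C=C1C(F)=CC(OC)=C(CC=C(C)C)C1=O | intermediate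
12 | 2-[1-(dimethylamino)-3-methylbut-2-en-1-yl]-3-fluoro-5-methoxy-6-(3-methylbut-2-en-1-yl)phenol (racemic; present as its zinc phenoxide) | COc1cc(F)c(C(C=C(C)C)N(C)C)c(O)c1CC=C(C)C | intermediate
13 | 5-fluoro-3-methoxy-6-(3-methylbut-2-en-1-ylidene)-2-(3-methylbut-2-en-1-yl)cyclohexa-2,4-dien-1-one | CC(C)=CC=C1C(F)=CC(OC)=C(CC=C(C)C)C1=O | intermediate
14 | 5-fluoro-7-methoxy-2,2-dimethyl-8-(3-methylbut-2-en-1-yl)-2H-chromene | COc1cc(F)c2C=CC(C)(C)Oc2c1CC=C(C)C | intermediate
15 | [5-fluoro-7-methoxy-2,2-dimethyl-8-(3-methylbut-2-en-1-yl)-2H-chromen-6-yl]lithium | COc1c([Li])c(F)c2C=CC(C)(C)Oc2c1CC=C(C)C | intermediate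
16 | 5-fluoro-7-methoxy-2,2-dimethyl-8-(3-methylbut-2-en-1-yl)-2H-chromene-6-carboxylic acid | COc1c(C(=O)O)c(F)c2C=CC(C)(C)Oc2c1CC=C(C)C | intermediate
17 | 3-methylbut-2-enal | CC(C)=CC=O | starting material
18 | 2,3-dibromo-3-methylbutanal (racemic) | CC(C)(Br)C(Br)C=O | intermediate
19 | 2-bromo-3-methylbut-2-enal | CC(C)=C(Br)C=O | intermediate
20 | 2-bromo-3-methylbut-2-en-1-ol | CC(C)=C(Br)CO | intermediate
21 | 1,2-dibromo-3-methylbut-2-ene | CC(C)=C(Br)CBr | intermediate
22 | 1-(2-hydroxy-4,5-dimethoxyphenyl)ethan-1-one | CC(=O)c1cc(OC)c(OC)cc1O | starting material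
23 | dilithium dianion of 22 (lithium enolate and lithium phenoxide) | [Li]OC(=C)c1cc(OC)c(OC)cc1O[Li] | intermediate
24 | 4-bromo-1-(2-hydroxy-4,5-dimethoxyphenyl)-5-methylhex-4-en-1-one | CC(C)=C(Br)CCC(=O)c1cc(OC)c(OC)cc1O | intermediate
25 | 7,8-dimethoxy-2-(propan-2-ylidene)-3,4-dihydro-1-benzoxepin-5(2H)-one | COc1cc2OC(=C(C)C)CCC(=O)c2cc1OC | intermediate
26 | 5-fluoro-7-methoxy-2,2-dimethyl-8-(3-methylbut-2-en-1-yl)-2H-chromene-6-carbonyl chloride | COc1c(C(Cl)=O)c(F)c2C=CC(C)(C)Oc2c1CC=C(C)C | intermediate
27 | lithium enolate of 25 (C4=C5 enolate) | COc1cc2OC(=C(C)C)CC=C(O[Li])c2cc1OC | intermediate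
28 | 4-[5-fluoro-7-methoxy-2,2-dimethyl-8-(3-methylbut-2-en-1-yl)-2H-chromene-6-carbonyl]-7,8-dimethoxy-2-(propan-2-ylidene)-3,4-dihydro-1-benzoxepin-5(2H)-one (racemic; C4 epimerisable) | COc1cc2OC(=C(C)C)CC(C(=O)c3c(OC)c(CC=C(C)C)c4OC(C)(C)C=Cc4c3F)C(=O)c2cc1OC | intermediate
29 | CNP0192589.0: 5-methoxy-6-prenylflavone with a 2,2-dimethylpyran fused at C7–C8 (O on C7) and a C3–CH2–C(=CMe2)–O–C2' oxepine, 4',5'-dimethoxy on ring B; no stereocentre | COc1cc2c(cc1OC)-c1oc3c4c(c(CC=C(C)C)c(OC)c3c(=O)c1CC(=C(C)C)O2)OC(C)(C)C=C4 | target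

**Step count and risks**
Total steps: 14. Longest linear sequence: 9 steps (steps 1–7, 13 and 14, from 3-fluoro-5-methoxyphenol); steps 8–12 form the convergent branch.

Steps most likely to fail:

1. Step 6 (proposed new method). The alkenyl transfer from zinc to the aminomethide may be slower than hydrolysis or oligomerisation of that intermediate, loss of dimethylamine may stall, or the aryne may be diverted into an ene reaction with a prenyl group. The fallback sets out from 8 and uses known chemistry only. Triflate 8 with CsF in DMF, followed by aqueous work-up, should give the salicylaldehyde 6-fluoro-2-hydroxy-4-methoxy-3-(3-methylbut-2-en-1-yl)benzaldehyde F1 by the established hydrolytic outcome of aryne insertion into DMF, with the same fluorine-controlled regiochemistry. Excess 2-methylprop-1-enylmagnesium bromide in THF at 0 °C should add to the aldehyde to give 3-fluoro-2-(1-hydroxy-3-methylbut-2-en-1-yl)-5-methoxy-6-(3-methylbut-2-en-1-yl)phenol F2. Warming F2 with catalytic pyridinium p-toluenesulfonate in toluene should dehydrate it to dienone 13, which closes by the same 6π oxa-electrocyclisation. The fallback returns to the route at 14.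

2. Step 12. Oxidative addition of the tetrasubstituted vinyl bromide to copper may be slow, and the seven-membered C–O closure may lose out to intermolecular coupling or to dehydrobromination towards an allene. The fallback sets out from 22 and makes the C–O bond by electrophilic cyclisation instead. The dianion of 22 (LiN(i-Pr)2, THF) is alkylated with 1-bromobut-2-yne to give 1-(2-hydroxy-4,5-dimethoxyphenyl)hex-4-yn-1-one F3. 7-Exo-dig iodoetherification of the phenoxide (I2, K2CO3, MeCN, 0 °C, anti addition) should give (E)-2-(1-iodoethylidene)-7,8-dimethoxy-3,4-dihydro-1-benzoxepin-5(2H)-one F4. Negishi coupling with MeZnCl and Pd(PPh3)4 in THF then installs the second methyl group. The fallback returns to the route at 25.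

3. Step 3. Metalation may drift to the position between fluorine and OMe, and the lithiated carbamate may undergo anionic Fries migration before it is allylated. The fallback sets out from 4 and places the prenyl group by a sigmatropic shift, so no second metalation is needed. LiAlH4 in THF cleaves the carbamate of 4 to 3-fluoro-5-methoxy-2-(trimethylsilyl)phenol F5. O-Allylation with methyl 2-methylbut-3-en-2-yl carbonate and Pd(PPh3)4 (zerovalent palladium) in THF gives 1-fluoro-5-methoxy-3-[(2-methylbut-3-en-2-yl)oxy]-2-(trimethylsilyl)benzene F6. Aromatic Claisen rearrangement in toluene at 110 °C should deliver the prenyl group to the only free ortho carbon. The fallback returns to the route at 7 and makes step 4 unnecessary.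

**Further compounds**
F1 | step 6 | 6-fluoro-2-hydroxy-4-methoxy-3-(3-methylbut-2-en-1-yl)benzaldehyde | COc1cc(F)c(C=O)c(O)c1CC=C(C)C
F2 | step 6 | 3-fluoro-2-(1-hydroxy-3-methylbut-2-en-1-yl)-5-methoxy-6-(3-methylbut-2-en-1-yl)phenol (racemic) | COc1cc(F)c(C(O)C=C(C)C)c(O)c1CC=C(C)C
F3 | step 12 | 1-(2-hydroxy-4,5-dimethoxyphenyl)hex-4-yn-1-one | CC#CCCC(=O)c1cc(OC)c(OC)cc1O
F4 | step 12 | (E)-2-(1-iodoethylidene)-7,8-dimethoxy-3,4-dihydro-1-benzoxepin-5(2H)-one | C/C(I)=C1/CCC(=O)c2cc(OC)c(OC)cc2O1
F5 | step 3 | 3-fluoro-5-methoxy-2-(trimethylsilyl)phenol | COc1cc(O)c([Si](C)(C)C)c(F)c1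
F6 | step 3 | 1-fluoro-5-methoxy-3-[(2-methylbut-3-en-2-yl)oxy]-2-(trimethylsilyl)benzene | COc1cc(OC(C)(C)C=C)c([Si](C)(C)C)c(F)c1
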